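Both C–O bonds of the 4H-pyran-4-one ring and the C3–C4 bond are cut. Because O1 is flanked by C2 and C6 and faces the C4 carbonyl across the ring, the heterocycle reduces to a single oxygen atom inserted between a C4–C5–C6 tribromoacryloyl fragment and the two alkyne carbons C2 and C3. One flask should then do three things: copper-catalysed acylation of a silyl-protected pent-1-yn-3-ol by 2,3,3-tribromoacryloyl chloride, hydration of the ynone, and attack of the enol oxygen on the CBr2 carbon with expulsion of bromide, giving the 5,6-dibromopyranone. The precursors are the acid chloride, which holds the C5 and C6 bromines, and the TBS ether of the alkynol; C3 bromination, desilylation and carbinol oxidation finish the synthesis.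

Key step: step 5

Assumption: the target has no stereocentre (it is an achiral 2-acyl-4-pyranone), so no enantiomer has to be chosen; the carbinol carbon carried through the route is racemic and is erased in the last step. Ring atoms keep the target's numbering in all intermediates (O1, C2 with the side chain, C3, C4 carbonyl, C5, C6), even where lowest-locant nomenclature would number the ring the other way.

Step 1
Reactants: 1 propiolic acid; 2 bromine
Product: 3 3-bromopropiolic acid
Conditions: KOH, Br2, H2O, 0 °C; then HCl (aq), 0 °C, Et2O extraction, no heating
Reagents that add atoms: bromine, BrBr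
Why: Hypobromite bromination of a terminal alkyne (the acetylide of the propiolate attacks electrophilic bromine) is the classical route to 3-bromopropiolic acid, which is kept cold and used at once because it loses CO2 when heated.

Step 2
Reactants: 3 3-bromopropiolic acid; 2 bromine
Product: 4 2,3,3-tribromoacrylic acid
Conditions: Br2 (1.05 equiv), CH2Cl2, 0 °C → rt
Reagents that add atoms: bromine, BrBr
Why: Electrophilic anti addition of bromine to the haloalkyne stops at the alkene stage because the tetrasubstituted, electron-poor tribromoacrylic acid does not take up more bromine under these conditions.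

Step 3
Reactants: 4 2,3,3-tribromoacrylic acid
Product: 5 2,3,3-tribromoacryloyl chloride
Conditions: (COCl)2 (1.3 equiv), DMF (cat.), CH2Cl2, 0 °C → rt; evaporate, use crude
Reagents that add atoms: oxalyl chloride, O=C(Cl)C(Cl)=O
Why: Acid chloride formation through the Vilsmeier chloride (oxalyl chloride, catalytic DMF) is mild, gives only gaseous by-products and cannot form a ketene since 4 has no α-hydrogen.

Step 4
Reactants: 6 rac-pent-1-yn-3-ol
Product: 7 rac-tert-butyldimethyl(pent-1-yn-3-yloxy)silane
Conditions: TBSCl (1.1 equiv), imidazole (2.2 equiv), CH2Cl2, 0 °C → rt
Reagents that add atoms: tert-butyldimethylsilyl chloride (TBSCl), CC(C)(C)[Si](C)(C)Cl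
Why: Standard imidazole-promoted silylation of the secondary propargylic alcohol masks the oxygen that would otherwise be acylated by 5 or close a furanone after hydration in step 5.

Step 5
Reactants: 5 2,3,3-tribromoacryloyl chloride; 7 rac-tert-butyldimethyl(pent-1-yn-3-yloxy)silane; 8 water
Product: 11 rac-5,6-dibromo-2-[1-(tert-butyldimethylsilyloxy)propyl]-4H-pyran-4-one, via tribromovinyl ynone 9 (not isolated), via diketone enol 10 (not isolated)
Conditions: CuI (5 mol%), Et3N (1.2 equiv), THF, Ar, 0 °C → rt; then H2O (10 equiv), K2CO3 (2.5 equiv), rt → 40 °C
Reagents that add atoms: water, O
Why: Proposed new method: a copper(I) acetylide formed from 7 with CuI and Et3N should be acylated by 5 (palladium-free acyl Sonogashira-type coupling, known for acid chlorides and terminal alkynes) to give the cross-conjugated ynone 9 with all three vinylic bromides intact, since Cu(I) does not insert into C–Br bonds at room temperature and 5 has no α-hydrogen from which a ketene could arise. Hydroxide from water and K2CO3 should then add in oxa-Michael fashion to the alkyne β-carbon (the future C2) to give the 1,3-diketone enol 10, whose enol(ate) oxygen attacks the dibromomethylene carbon (the future C6) and expels bromide by addition–elimination, so that C3–C4, O1–C2 and O1–C6 are all made in one flask. The closest known chemistry is the three-component acid chloride/alkyne coupling, conjugate addition and ring closure by halide displacement that leads to thiochromenones and 4-quinolones, together with the closure of 2-hydroxyaryl β,β-dihalovinyl ketones to 2-halochromones; new here is water as the stitching atom combined with a vinylic bromide as the leaving group. The single ring, the pyranone, closes in a 6-endo-trig mode (vinylic substitution at C6 with C5=C6 inside the new ring), and whichever geminal bromide leaves, one remains on C6. No stereocentre is created and the racemic carbinol carbon is a spectator. The selectivity required is attack of oxygen on the ynone before the CBr2 carbon, which the substrate should secure because the sp β-carbon is unhindered and fully conjugated whereas the tribromovinyl ketone is twisted out of conjugation by its α-bromine and shielded by two bromines; the silyl ether keeps the carbinol oxygen from closing a furanone, and the regiochemistry of hydration is fixed because only the β-carbon of the ynone is electrophilic.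

Step 6
Reactants: 11 rac-5,6-dibromo-2-[1-(tert-butyldimethylsilyloxy)propyl]-4H-pyran-4-one; 2 bromine
Product: 13 rac-3,5,6-tribromo-2-[1-(tert-butyldimethylsilyloxy)propyl]-4H-pyran-4-one, via dibromide adduct 12 (not isolated)
Conditions: Br2 (1.1 equiv), CH2Cl2, dark, 0 °C → rt; then iPr2NEt (1.5 equiv), 0 °C
Reagents that add atoms: bromine, BrBr
Why: Electrophilic bromination by addition–elimination, the standard entry to 3-bromo-4-pyranones and 3-bromochromones: bromine adds across C2=C3, whose C3 is the nucleophilic β-carbon of the O1–C2=C3–C4=O vinylogous ester and the only C–H position of the ring, and the hindered amine removes HBr from dibromide 12 without attacking C6, while the fully substituted, electron-poor C5=C6 bond stays untouched.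

Step 7
Reactants: 13 rac-3,5,6-tribromo-2-[1-(tert-butyldimethylsilyloxy)propyl]-4H-pyran-4-one
Product: 14 rac-3,5,6-tribromo-2-(1-hydroxypropyl)-4H-pyran-4-one
Conditions: 48% aq. HF, MeCN, 0 °C → rt (plastic vessel)
Reagents that add atoms: none
Why: Acid-mediated fluoride cleavage of the TBS ether with aqueous HF in acetonitrile is neither basic nor strongly nucleophilic, so the C6 bromide (a vinylogous acyl bromide that TBAF or alkoxide could displace) should survive.

Step 8
Reactants: 14 rac-3,5,6-tribromo-2-(1-hydroxypropyl)-4H-pyran-4-one
Product: 15 3,5,6-tribromo-2-propanoyl-4H-pyran-4-one
Conditions: Dess–Martin periodinane (1.3 equiv), CH2Cl2, 0 °C → rt; dilute with Et2O/hexane, filter through silica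
Reagents that add atoms: none
Why: Dess–Martin oxidation converts the secondary carbinol into the ketone under neutral, non-nucleophilic conditions and thereby removes the only stereocentre, and work-up by filtration avoids thiosulfate, which could attack C6.

Compound list
1 | propiolic acid (prop-2-ynoic acid) | C#CC(=O)O | starting material
2 | bromine | BrBr | starting material
3 | 3-bromopropiolic acid | OC(=O)C#CBr | intermediate
4 | 2,3,3-tribromoacrylic acid | OC(=O)C(Br)=C(Br)Br | intermediate
5 | 2,3,3-tribromoacryloyl chloride | O=C(Cl)C(Br)=C(Br)Br | intermediate
6 | rac-pent-1-yn-3-ol | CCC(O)C#C | starting material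
7 | rac-tert-butyldimethyl(pent-1-yn-3-yloxy)silane | CCC(O[Si](C)(C)C(C)(C)C)C#C | intermediate
8 | water | O | starting material
9 | rac-1,1,2-tribromo-6-(tert-butyldimethylsilyloxy)oct-1-en-4-yn-3-one | CCC(O[Si](C)(C)C(C)(C)C)C#CC(=O)C(Br)=C(Br)Br | intermediate (not isolated)
10 | rac-(4Z)-1,1,2-tribromo-6-(tert-butyldimethylsilyloxy)-5-hydroxyocta-1,4-dien-3-one (enol of the 1,3-diketone) | CCC(O[Si](C)(C)C(C)(C)C)/C(O)=C/C(=O)C(Br)=C(Br)Br | intermediate (not isolated)
11 | rac-5,6-dibromo-2-[1-(tert-butyldimethylsilyloxy)propyl]-4H-pyran-4-one | CCC(O[Si](C)(C)C(C)(C)C)c1cc(=O)c(Br)c(Br)o1 | intermediate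
12 | 2,3,5,6-tetrabromo-2-[1-(tert-butyldimethylsilyloxy)propyl]-2,3-dihydro-4H-pyran-4-one (racemic, mixture of diastereomers) | CCC(O[Si](C)(C)C(C)(C)C)C1(Br)OC(Br)=C(Br)C(=O)C1Br | intermediate (not isolated)
13 | rac-3,5,6-tribromo-2-[1-(tert-butyldimethylsilyloxy)propyl]-4H-pyran-4-one | CCC(O[Si](C)(C)C(C)(C)C)c1oc(Br)c(Br)c(=O)c1Br | intermediate
14 | rac-3,5,6-tribromo-2-(1-hydroxypropyl)-4H-pyran-4-one | CCC(O)c1oc(Br)c(Br)c(=O)c1Br | intermediate
15 | 3,5,6-tribromo-2-propanoyl-4H-pyran-4-one (achiral) | CCC(=O)c1oc(Br)c(Br)c(=O)c1Br | target

Total step count: 8
Longest linear sequence: 7 steps (steps 1, 2, 3, 5, 6, 7, 8, from propiolic acid)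

Steps most likely to fail

Step 5 (proposed new method). The three events may not mesh. Hydroxide could attack the dibromomethylene carbon or displace the C6 bromide of the product. The ynone could be consumed by isomerisation or oligomerisation before it is hydrated. Chloride could exchange into the activated vinylic positions. The fallback uses known chemistry, sets out from 7 and 5 and comes back at 11; it builds the diketone by enolate acylation, so that neither an ynone nor free hydroxide is needed. Alkyne 7 would be hydrated in the Markovnikov sense (gold(I) catalyst such as (Ph3P)AuNTf2, wet dioxane, rt) to the methyl ketone rac-3-(tert-butyldimethylsilyloxy)pentan-2-one F1. Soft enolisation of this ketone on the methyl side (MgBr2·OEt2, iPr2NEt, CH2Cl2) and C-acylation with acid chloride 5 should give the 1,3-diketone, isolated as its enol 10. Mild base (K2CO3, MeCN, rt) would then close the ring by intramolecular vinylic substitution, the closure type known from 2-halochromone synthesis, to reach 11.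

Step 6. Electrophilic attack at C3 may be too slow on a ring that already carries two bromines, so that loss of the silyl group to HBr or attack of the amine at C6 overtakes the substitution. The fallback sets out from 7 and 5 and comes back at 13; it installs the C3 bromine before the ring exists. Diketone enol 10 would be prepared and isolated by the enolate acylation described above (hydration of 7 to F1, then acylation with 5). Its central carbon would be brominated with NBS (CH2Cl2, 0 °C, the standard α-halogenation of a 1,3-diketone) to give rac-1,1,2,4-tetrabromo-6-(tert-butyldimethylsilyloxy)oct-1-ene-3,5-dione F2. K2CO3 in MeCN should then close the ring with loss of bromide and deliver 13 directly.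

Step 7. Cleavage of the hindered secondary silyl ether next to the C3 bromine may be incomplete, or the free carbinol may be lost through displacement of the C6 bromide during its isolation. The fallback sets out from 13 and comes back at 15, skipping 14. Jones reagent (CrO3, H2SO4, acetone, 0 °C, short contact time) is known to convert TBS ethers of secondary alcohols directly into ketones by acidic desilylation and oxidation in the same flask. This path makes no compound outside the list (F0).

Further compounds
F1 | step 5 | rac-3-(tert-butyldimethylsilyloxy)pentan-2-one | CCC(O[Si](C)(C)C(C)(C)C)C(C)=O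
F2 | step 6 | rac-1,1,2,4-tetrabromo-6-(tert-butyldimethylsilyloxy)oct-1-ene-3,5-dione (mixture of diastereomers) | CCC(O[Si](C)(C)C(C)(C)C)C(=O)C(Br)C(=O)C(Br)=C(Br)Br
F0 | step 7 | none | none
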